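**Retrosynthetic overview**

1. Numbering: flavanone rings A and C (O1, C2 to C8a), phenyl ring B, pyranone ring D (primed atoms). The strategy rests on ring D: O1', C6' (ethyl) and C5' (methyl) are an intact 3-pentanone, and C2'–C3'–C4' is a malonyl unit whose central carbon C3' is already bonded to C6 of ring A.
2. Key disconnection: C4'–C5' and O1'–C2' (3-pentanone plus an aryl(chlorocarbonyl)ketene). Ring D is formed first, and the crowded C6–C3' bond is made earlier as a malonate C-arylation of an aryl bromide.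
3. The three ring A oxygens are told apart before the key step: O1 as a benzyl ether, O5 and O7 as methyl ethers (borylation–oxidation of 2-bromo-1,3-dimethoxybenzene).
4. Ring C second: C-acetylation ortho to the freed O1 phenol, formate Claisen condensation and dehydration to the chromone; then demethylation and C8 prenylation by Claisen rearrangement from O7.
5. C2 (S) last: palladium/(R)-t-BuPyOx conjugate addition of phenylboronic acid (ring B) to the chromone, then removal of the MOM groups.

Key step: step 6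

Remark (assumption): the MOM group on the pyranone is drawn on O4' (2-pyranone form); an isomer alkylated on the lactone carbonyl oxygen would protect equally well and give the same hydroxypyranone in step 17.

**Route**

Step 1
Reactants: 1 2-bromo-1,3-dimethoxybenzene; 2 bis(pinacolato)diboron
Product: 4 4-bromo-3,5-dimethoxyphenol, via pinacol boronate 3 (not isolated)
Conditions: [Ir(OMe)(cod)]2 (cat.), dtbpy (cat.), THF, 80 °C; then KHSO5 (Oxone), acetone/H2O, rt
Reagents that add atoms: potassium peroxymonosulfate, [K+].[O-]S(=O)(=O)OO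
Why: Sterically governed iridium-catalysed aromatic C–H borylation should occur at C5, the only C–H not flanked by a substituent, with the C–Br bond untouched, and oxidation of the C–B bond then gives the phenol (one-pot borylation–oxidation).

Step 2
Reactants: 4 4-bromo-3,5-dimethoxyphenol; 5 benzyl bromide
Product: 6 5-(benzyloxy)-2-bromo-1,3-dimethoxybenzene
Conditions: K2CO3, DMF, rt
Reagents that add atoms: none
Why: Williamson etherification of the phenoxide, which marks the future ring oxygen O1 with a group that can later be removed in the presence of the two methyl ethers.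

Step 3
Reactants: 6 5-(benzyloxy)-2-bromo-1,3-dimethoxybenzene; 7 diethyl malonate
Product: 8 diethyl 2-[4-(benzyloxy)-2,6-dimethoxyphenyl]malonate
Conditions: Pd2(dba)3 (cat.), P(t-Bu)3·HBF4 (cat.), K3PO4, toluene, 100 °C
Reagents that add atoms: none
Why: Palladium-catalysed α-arylation of a malonate (Buchwald–Hartwig type), in which the bulky electron-rich phosphine allows oxidative addition into the electron-rich, doubly ortho-substituted bromide and fast reductive elimination, while the acidic product is held as its enolate so that no second arylation follows; this makes the C6–C3' bond.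

Step 4
Reactants: 8 diethyl 2-[4-(benzyloxy)-2,6-dimethoxyphenyl]malonate
Product: 9 2-[4-(benzyloxy)-2,6-dimethoxyphenyl]malonic acid
Conditions: KOH, EtOH/H2O, 60 °C; then aq. HCl, 0 °C
Reagents that add atoms: potassium hydroxide, [K+].[OH-]
Why: Saponification of the hindered diester, with cold acidification so that the arylmalonic acid does not decarboxylate.

Step 5
Reactants: 9 2-[4-(benzyloxy)-2,6-dimethoxyphenyl]malonic acid
Product: 11 (chlorocarbonyl)[4-(benzyloxy)-2,6-dimethoxyphenyl]ketene, via malonyl dichloride 10 (not isolated)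
Conditions: (COCl)2, DMF (cat.), CH2Cl2, 0 °C to rt; evaporate; toluene, 90 °C, N2 stream
Reagents that add atoms: oxalyl chloride, O=C(Cl)C(=O)Cl
Why: Acid chloride formation followed by thermal 1,2-elimination of HCl from the doubly activated benzylic C–H is the standard route from monosubstituted malonic acids to (chlorocarbonyl)ketenes, and oxalyl chloride is used instead of hot thionyl chloride to spare the electron-rich ring; the crude ketene is used directly.

Step 6
Reactants: 11 (chlorocarbonyl)[4-(benzyloxy)-2,6-dimethoxyphenyl]ketene; 12 3-pentanone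
Product: 14 3-[4-(benzyloxy)-2,6-dimethoxyphenyl]-6-ethyl-4-hydroxy-5-methyl-2H-pyran-2-one, via diketo acid chloride 13 (not isolated)
Conditions: 12 (5 equiv), toluene, 110 °C, N2 stream
Reagents that add atoms: none
Why: The acid-catalysed enol of 3-pentanone adds through C2 to the central ketene carbon of 11 (C4'–C5' bond) to give the β-diketo acid chloride 13, whose ethyl ketone enol oxygen then attacks the acyl chloride (O1'–C2' bond) with loss of HCl, and tautomerisation gives the hydroxypyranone. This is the known condensation of enolisable ketones with aryl(chlorocarbonyl)ketenes to 3-aryl-4-hydroxy-2-pyranones. The one ring formed, ring D, closes by a six-membered O-acylation (6-exo-trig lactonisation) on the preformed C6–C3' bond, so the aryl–pyranone bond flanked by four ortho substituents never has to be made by a biaryl coupling. No stereocentre is created. The step needs chemoselectivity for C,O-annulation over simple enol ester formation and over capture of the ketene by an ortho methoxy oxygen; the carbon nucleophilicity of the enol towards the ketene, the excess of ketone and the removal of HCl should secure the first, and methyl rather than benzyl ortho ethers disfavour the dealkylative side reaction. Regiochemistry is not in question because 3-pentanone has a single enol, which places methyl at C5' and ethyl at C6'.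

Step 7
Reactants: 14 3-[4-(benzyloxy)-2,6-dimethoxyphenyl]-6-ethyl-4-hydroxy-5-methyl-2H-pyran-2-one
Product: 15 6-ethyl-4-hydroxy-3-(4-hydroxy-2,6-dimethoxyphenyl)-5-methyl-2H-pyran-2-one
Conditions: H2 (1 atm), Pd/C (10%), EtOAc/MeOH, rt
Reagents that add atoms: none
Why: Hydrogenolysis of the single benzyl ether unveils only the para phenol (future O1), the methyl ethers and the fully substituted pyranone being inert.

Step 8
Reactants: 15 6-ethyl-4-hydroxy-3-(4-hydroxy-2,6-dimethoxyphenyl)-5-methyl-2H-pyran-2-one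
Product: 16 3-(3-acetyl-4-hydroxy-2,6-dimethoxyphenyl)-6-ethyl-4-hydroxy-5-methyl-2H-pyran-2-one
Conditions: AcOH, BF3·OEt2, 90 °C; aq. NaOAc work-up
Reagents that add atoms: acetic acid, CC(=O)O
Why: Friedel–Crafts (Nencki-type) C-acetylation ortho to the free phenol, where the two open ring positions are equivalent and the first acyl group deactivates the ring against a second.

Step 9
Reactants: 16 3-(3-acetyl-4-hydroxy-2,6-dimethoxyphenyl)-6-ethyl-4-hydroxy-5-methyl-2H-pyran-2-one
Product: 18 6-(6-ethyl-4-hydroxy-5-methyl-2-oxo-2H-pyran-3-yl)-5,7-dimethoxy-4H-chromen-4-one, via 2-hydroxychromanone 17 (not isolated)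
Conditions: NaH, HCO2Et, THF, 0 °C to rt; then conc. HCl, AcOH, 50 °C
Reagents that add atoms: ethyl formate, CCOC=O
Why: Claisen condensation of the methyl ketone with ethyl formate gives a β-keto aldehyde that closes to the 2-hydroxychromanone and is dehydrated by acid (classical chromone synthesis), and since only the para oxygen is free, ring C is fused in the one sense that puts the pyranone at C6.

Step 10
Reactants: 18 6-(6-ethyl-4-hydroxy-5-methyl-2-oxo-2H-pyran-3-yl)-5,7-dimethoxy-4H-chromen-4-one
Product: 19 6-(6-ethyl-4-hydroxy-5-methyl-2-oxo-2H-pyran-3-yl)-5,7-dihydroxy-4H-chromen-4-one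
Conditions: BBr3, CH2Cl2, −78 °C to rt; then MeOH, H2O
Reagents that add atoms: none
Why: Lewis acid ether cleavage removes both methyl ethers, which are twisted out of plane by two ortho neighbours and should cleave readily, and it is done on the robust achiral chromone before the acid-sensitive prenyl group and the stereocentre exist.

Step 11
Reactants: 19 6-(6-ethyl-4-hydroxy-5-methyl-2-oxo-2H-pyran-3-yl)-5,7-dihydroxy-4H-chromen-4-one
Product: 20 6-[6-ethyl-4-(methoxymethoxy)-5-methyl-2-oxo-2H-pyran-3-yl]-5,7-dihydroxy-4H-chromen-4-one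
Conditions: MOMCl (1.0 equiv), i-Pr2NEt (1.0 equiv), CH2Cl2/DMF, −20 °C
Reagents that add atoms: chloromethyl methyl ether, COCCl
Why: With one equivalent of base only the most acidic hydroxyl, the vinylogous carboxylic acid of the pyranone (about two pKa units below the 7-OH, the 5-OH being chelated), is ionised and O-alkylated (acetal protection).

Step 12
Reactants: 20 6-[6-ethyl-4-(methoxymethoxy)-5-methyl-2-oxo-2H-pyran-3-yl]-5,7-dihydroxy-4H-chromen-4-one; 21 3-chloro-3-methylbut-1-yne
Product: 22 6-[6-ethyl-4-(methoxymethoxy)-5-methyl-2-oxo-2H-pyran-3-yl]-5-hydroxy-7-[(2-methylbut-3-yn-2-yl)oxy]-4H-chromen-4-one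
Conditions: CuCl2·2H2O (cat.), DBU, MeCN, 0 °C
Reagents that add atoms: none
Why: Copper-catalysed propargylic substitution of the tertiary chloride by the 7-phenoxide gives the 1,1-dimethylpropargyl ether, the chelated 5-OH being much less acidic and unreactive.

Step 13
Reactants: 22 6-[6-ethyl-4-(methoxymethoxy)-5-methyl-2-oxo-2H-pyran-3-yl]-5-hydroxy-7-[(2-methylbut-3-yn-2-yl)oxy]-4H-chromen-4-one
Product: 23 6-[6-ethyl-4-(methoxymethoxy)-5-methyl-2-oxo-2H-pyran-3-yl]-5-hydroxy-7-[(2-methylbut-3-en-2-yl)oxy]-4H-chromen-4-one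
Conditions: H2 (1 atm), Pd/CaCO3 poisoned with Pb(OAc)2 (Lindlar catalyst), quinoline, EtOAc, rt
Reagents that add atoms: none
Why: Lindlar semi-hydrogenation stops the terminal alkyne at the 1,1-dimethylallyl ether and should not touch the chromone enone or the pyranone.

Step 14
Reactants: 23 6-[6-ethyl-4-(methoxymethoxy)-5-methyl-2-oxo-2H-pyran-3-yl]-5-hydroxy-7-[(2-methylbut-3-en-2-yl)oxy]-4H-chromen-4-one
Product: 24 6-[6-ethyl-4-(methoxymethoxy)-5-methyl-2-oxo-2H-pyran-3-yl]-5,7-dihydroxy-8-(3-methylbut-2-en-1-yl)-4H-chromen-4-one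
Conditions: toluene, 110 °C
Reagents that add atoms: none
Why: Aromatic Claisen rearrangement of the tertiary allyl ether delivers the prenyl group to C8, the only free ortho position because C6 carries the pyranone, and rearomatisation returns the 7-OH.

Step 15
Reactants: 24 6-[6-ethyl-4-(methoxymethoxy)-5-methyl-2-oxo-2H-pyran-3-yl]-5,7-dihydroxy-8-(3-methylbut-2-en-1-yl)-4H-chromen-4-one
Product: 25 6-[6-ethyl-4-(methoxymethoxy)-5-methyl-2-oxo-2H-pyran-3-yl]-5-hydroxy-7-(methoxymethoxy)-8-(3-methylbut-2-en-1-yl)-4H-chromen-4-one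
Conditions: MOMCl, i-Pr2NEt, CH2Cl2, 0 °C to rt
Reagents that add atoms: chloromethyl methyl ether, COCCl
Why: MOM protection of the 7-OH (the chelated 5-OH stays free) is needed because a free phenol next to the prenyl group could undergo Wacker-type cyclisation under the palladium conditions of the next step.

Step 16
Reactants: 25 6-[6-ethyl-4-(methoxymethoxy)-5-methyl-2-oxo-2H-pyran-3-yl]-5-hydroxy-7-(methoxymethoxy)-8-(3-methylbut-2-en-1-yl)-4H-chromen-4-one; 26 phenylboronic acid
Product: 27 (2S)-6-[6-ethyl-4-(methoxymethoxy)-5-methyl-2-oxo-2H-pyran-3-yl]-5-hydroxy-7-(methoxymethoxy)-8-(3-methylbut-2-en-1-yl)-2-phenylchroman-4-one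
Conditions: Pd(OCOCF3)2 (cat.), (R)-t-BuPyOx (cat.), NH4PF6, H2O, ClCH2CH2Cl, 60 °C
Reagents that add atoms: none
Why: Palladium-catalysed asymmetric conjugate addition of an arylboronic acid to a chromone, in which the cationic phenylpalladium pyridine-oxazoline complex adds across C2=C3 and the enolate is protonated, and the tert-butyl group of the (R)-ligand should direct phenyl to the face of C2 that gives the (2S)-flavanone, by analogy with the sense of induction of this ligand class on cyclic enones.

Step 17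
Reactants: 27 (2S)-6-[6-ethyl-4-(methoxymethoxy)-5-methyl-2-oxo-2H-pyran-3-yl]-5-hydroxy-7-(methoxymethoxy)-8-(3-methylbut-2-en-1-yl)-2-phenylchroman-4-one
Product: 28 (2S)-6-(6-ethyl-4-hydroxy-5-methyl-2-oxo-2H-pyran-3-yl)-5,7-dihydroxy-8-(3-methylbut-2-en-1-yl)-2-phenylchroman-4-one (CNP0482269.1)
Conditions: 3 M HCl, MeOH, 40 °C
Reagents that add atoms: none
Why: Acid-catalysed acetal hydrolysis removes both MOM groups under conditions that should be too mild to cyclise the prenyl group onto O7 or to epimerise C2.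

**Compound list**

1 | 2-bromo-1,3-dimethoxybenzene | COc1cccc(OC)c1Br | starting material
2 | bis(pinacolato)diboron | CC1(C)OB(OC1(C)C)B1OC(C)(C)C(C)(C)O1 | starting material
3 | 2-(4-bromo-3,5-dimethoxyphenyl)-4,4,5,5-tetramethyl-1,3,2-dioxaborolane | COc1cc(B2OC(C)(C)C(C)(C)O2)cc(OC)c1Br | intermediate (not isolated)
4 | 4-bromo-3,5-dimethoxyphenol | COc1cc(O)cc(OC)c1Br | intermediate
5 | benzyl bromide | BrCc1ccccc1 | starting material
6 | 5-(benzyloxy)-2-bromo-1,3-dimethoxybenzene | COc1cc(OCc2ccccc2)cc(OC)c1Br | intermediate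
7 | diethyl malonate | CCOC(=O)CC(=O)OCC | starting material
8 | diethyl 2-[4-(benzyloxy)-2,6-dimethoxyphenyl]malonate | CCOC(=O)C(C(=O)OCC)c1c(OC)cc(OCc2ccccc2)cc1OC | intermediate
9 | 2-[4-(benzyloxy)-2,6-dimethoxyphenyl]malonic acid | OC(=O)C(C(=O)O)c1c(OC)cc(OCc2ccccc2)cc1OC | intermediate
10 | 2-[4-(benzyloxy)-2,6-dimethoxyphenyl]malonyl dichloride | O=C(Cl)C(C(=O)Cl)c1c(OC)cc(OCc2ccccc2)cc1OC | intermediate (not isolated)
11 | (chlorocarbonyl)[4-(benzyloxy)-2,6-dimethoxyphenyl]ketene | O=C=C(C(=O)Cl)c1c(OC)cc(OCc2ccccc2)cc1OC | intermediate (key-step precursor)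
12 | 3-pentanone | CCC(=O)CC | starting material
13 | 2-[4-(benzyloxy)-2,6-dimethoxyphenyl]-4-methyl-3,5-dioxoheptanoyl chloride | CCC(=O)C(C)C(=O)C(C(=O)Cl)c1c(OC)cc(OCc2ccccc2)cc1OC | intermediate (not isolated)
14 | 3-[4-(benzyloxy)-2,6-dimethoxyphenyl]-6-ethyl-4-hydroxy-5-methyl-2H-pyran-2-one | CCc1oc(=O)c(-c2c(OC)cc(OCc3ccccc3)cc2OC)c(O)c1C | intermediate (key-step product)
15 | 6-ethyl-4-hydroxy-3-(4-hydroxy-2,6-dimethoxyphenyl)-5-methyl-2H-pyran-2-one | CCc1oc(=O)c(-c2c(OC)cc(O)cc2OC)c(O)c1C | intermediate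
16 | 3-(3-acetyl-4-hydroxy-2,6-dimethoxyphenyl)-6-ethyl-4-hydroxy-5-methyl-2H-pyran-2-one | CCc1oc(=O)c(-c2c(OC)cc(O)c(C(C)=O)c2OC)c(O)c1C | intermediate
17 | 6-(6-ethyl-4-hydroxy-5-methyl-2-oxo-2H-pyran-3-yl)-2-hydroxy-5,7-dimethoxychroman-4-one | CCc1oc(=O)c(-c2c(OC)cc3OC(O)CC(=O)c3c2OC)c(O)c1C | intermediate (not isolated)
18 | 6-(6-ethyl-4-hydroxy-5-methyl-2-oxo-2H-pyran-3-yl)-5,7-dimethoxy-4H-chromen-4-one | CCc1oc(=O)c(-c2c(OC)cc3occc(=O)c3c2OC)c(O)c1C | intermediate
19 | 6-(6-ethyl-4-hydroxy-5-methyl-2-oxo-2H-pyran-3-yl)-5,7-dihydroxy-4H-chromen-4-one | CCc1oc(=O)c(-c2c(O)cc3occc(=O)c3c2O)c(O)c1C | intermediate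
20 | 6-[6-ethyl-4-(methoxymethoxy)-5-methyl-2-oxo-2H-pyran-3-yl]-5,7-dihydroxy-4H-chromen-4-one | CCc1oc(=O)c(-c2c(O)cc3occc(=O)c3c2O)c(OCOC)c1C | intermediate
21 | 3-chloro-3-methylbut-1-yne | CC(C)(Cl)C#C | starting material
22 | 6-[6-ethyl-4-(methoxymethoxy)-5-methyl-2-oxo-2H-pyran-3-yl]-5-hydroxy-7-[(2-methylbut-3-yn-2-yl)oxy]-4H-chromen-4-one | CCc1oc(=O)c(-c2c(OC(C)(C)C#C)cc3occc(=O)c3c2O)c(OCOC)c1C | intermediate
23 | 6-[6-ethyl-4-(methoxymethoxy)-5-methyl-2-oxo-2H-pyran-3-yl]-5-hydroxy-7-[(2-methylbut-3-en-2-yl)oxy]-4H-chromen-4-one | CCc1oc(=O)c(-c2c(OC(C)(C)C=C)cc3occc(=O)c3c2O)c(OCOC)c1C | intermediate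
24 | 6-[6-ethyl-4-(methoxymethoxy)-5-methyl-2-oxo-2H-pyran-3-yl]-5,7-dihydroxy-8-(3-methylbut-2-en-1-yl)-4H-chromen-4-one | CCc1oc(=O)c(-c2c(O)c(CC=C(C)C)c3occc(=O)c3c2O)c(OCOC)c1C | intermediate
25 | 6-[6-ethyl-4-(methoxymethoxy)-5-methyl-2-oxo-2H-pyran-3-yl]-5-hydroxy-7-(methoxymethoxy)-8-(3-methylbut-2-en-1-yl)-4H-chromen-4-one | CCc1oc(=O)c(-c2c(OCOC)c(CC=C(C)C)c3occc(=O)c3c2O)c(OCOC)c1C | intermediate
26 | phenylboronic acid | OB(O)c1ccccc1 | starting material
27 | (2S)-6-[6-ethyl-4-(methoxymethoxy)-5-methyl-2-oxo-2H-pyran-3-yl]-5-hydroxy-7-(methoxymethoxy)-8-(3-methylbut-2-en-1-yl)-2-phenylchroman-4-one | CCc1oc(=O)c(-c2c(OCOC)c(CC=C(C)C)c3c(c2O)C(=O)C[C@@H](c2ccccc2)O3)c(OCOC)c1C | intermediate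
28 | (2S)-6-(6-ethyl-4-hydroxy-5-methyl-2-oxo-2H-pyran-3-yl)-5,7-dihydroxy-8-(3-methylbut-2-en-1-yl)-2-phenylchroman-4-one | CCc1oc(=O)c(-c2c(O)c(CC=C(C)C)c3c(c2O)C(=O)C[C@@H](c2ccccc2)O3)c(O)c1C | target

**Step count**

Total step count: 17. Longest linear sequence: 17 (steps 1 to 17, from compound 1).

**Steps most likely to fail**

Step 6 (key annulation). The hindered, electron-rich ketene may be captured by an ortho methoxy oxygen (dealkylative lactonisation) or may oligomerise before the slowly formed enol adds. The fallback makes the aryl–pyranone bond by Pinhey arylation of a preformed pyranone. Setting out from 12, silylation (TMSCl, NaI, Et3N, MeCN) would give trimethyl(pent-2-en-3-yloxy)silane F1, and its known condensation with malonyl dichloride (Et2O, −78 °C to rt) would give 6-ethyl-4-hydroxy-5-methyl-2H-pyran-2-one F2. Setting out from 6, bromine–lithium exchange (n-BuLi, THF, −78 °C) and quenching with Bu3SnCl would give [4-(benzyloxy)-2,6-dimethoxyphenyl]tributylstannane F3, and tin–lead exchange with Pb(OAc)4 (Hg(OAc)2 cat., CHCl3) would give [4-(benzyloxy)-2,6-dimethoxyphenyl]lead triacetate F4. Heating F2 and F4 in CHCl3/pyridine at 60 °C should arylate C3' by ligand coupling, and the route is rejoined at compound 14.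

Step 16 (asymmetric conjugate addition). The chelating 5-hydroxy-4-keto unit may sequester the catalyst, the electron-rich chromone may react slowly, or facial selectivity may be poor. The fallback separates C–C bond formation from stereocontrol. Setting out from 25, addition of 26 with the more active achiral catalyst Pd(OCOCF3)2/2,2'-bipyridine (aq. AcOH/THF, 60 °C) would give the racemic flavanone F5. Kinetic resolution by Noyori transfer hydrogenation (RuCl(p-cymene)[(R,R)-TsDPEN], HCO2H/Et3N, rt) follows. This catalyst antipode reduces aryl ketones to (R)-carbinols, so it is expected to consume the (2R)-ketone as the cis-(2R,4R)-flavan-4-ol F6 and leave the (2S)-ketone. Chromatographic separation rejoins the route at compound 27, at the cost of half of the material.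

Step 11 (selective protection of the pyranone hydroxyl). The acidity gap to the 7-OH is only about two pKa units, so alkylation may be unselective. The fallback takes O7 out of the prenylation altogether. Setting out from 19, iodination at C8, the only free ring position (N-iodosuccinimide, DMF, 0 °C), would give 6-(6-ethyl-4-hydroxy-5-methyl-2-oxo-2H-pyran-3-yl)-5,7-dihydroxy-8-iodo-4H-chromen-4-one F7. Exhaustive MOM protection of the pyranone and 7-hydroxyls (excess MOMCl, i-Pr2NEt, CH2Cl2) would give 6-[6-ethyl-4-(methoxymethoxy)-5-methyl-2-oxo-2H-pyran-3-yl]-5-hydroxy-8-iodo-7-(methoxymethoxy)-4H-chromen-4-one F8. Stille coupling with tributyl(3-methylbut-2-en-1-yl)stannane (Pd(PPh3)4, DMF, 90 °C) would install the prenyl group, and the route is rejoined at compound 25, bypassing steps 12 to 15.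

**Further compounds**

F1 | step 6 | trimethyl(pent-2-en-3-yloxy)silane | CC=C(CC)O[Si](C)(C)C
F2 | step 6 | 6-ethyl-4-hydroxy-5-methyl-2H-pyran-2-one | CCc1oc(=O)cc(O)c1C
F3 | step 6 | [4-(benzyloxy)-2,6-dimethoxyphenyl]tributylstannane | CCCC[Sn](CCCC)(CCCC)c1c(OC)cc(OCc2ccccc2)cc1OC
F4 | step 6 | [4-(benzyloxy)-2,6-dimethoxyphenyl]lead triacetate | CC(=O)O[Pb](OC(C)=O)(OC(C)=O)c1c(OC)cc(OCc2ccccc2)cc1OC
F5 | step 16 | racemic 6-[6-ethyl-4-(methoxymethoxy)-5-methyl-2-oxo-2H-pyran-3-yl]-5-hydroxy-7-(methoxymethoxy)-8-(3-methylbut-2-en-1-yl)-2-phenylchroman-4-one | CCc1oc(=O)c(-c2c(OCOC)c(CC=C(C)C)c3c(c2O)C(=O)CC(c2ccccc2)O3)c(OCOC)c1C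
F6 | step 16 | (2R,4R)-6-[6-ethyl-4-(methoxymethoxy)-5-methyl-2-oxo-2H-pyran-3-yl]-7-(methoxymethoxy)-8-(3-methylbut-2-en-1-yl)-2-phenylchromane-4,5-diol | CCc1oc(=O)c(-c2c(OCOC)c(CC=C(C)C)c3c(c2O)[C@H](O)C[C@H](c2ccccc2)O3)c(OCOC)c1C
F7 | step 11 | 6-(6-ethyl-4-hydroxy-5-methyl-2-oxo-2H-pyran-3-yl)-5,7-dihydroxy-8-iodo-4H-chromen-4-one | CCc1oc(=O)c(-c2c(O)c(I)c3occc(=O)c3c2O)c(O)c1C
F8 | step 11 | 6-[6-ethyl-4-(methoxymethoxy)-5-methyl-2-oxo-2H-pyran-3-yl]-5-hydroxy-8-iodo-7-(methoxymethoxy)-4H-chromen-4-one | CCc1oc(=O)c(-c2c(OCOC)c(I)c3occc(=O)c3c2O)c(OCOC)c1C
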